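**Plan**

- Retrosynthesis: the three methoxymethyl acetals and the C3–O bond are removed first (the C3 hydroxyl comes from lithiation–borylation–oxidation of a flavone). Ring C is then cut at C8a–O1, C4a–C4 and O1–C2, leaving a ring A aryne and 3-[4-(methoxymethoxy)phenyl]propiolic acid.
- Enabling feature: C4a and C8a are adjacent carbons of ring A that end up carrying the C4 carbonyl and O1. The C5 oxygen sits beside C4a and the C8 carbon bearing the 2-methylbut-3-en-2-yl group sits beside C8a, so a C4a≡C8a aryne polarised by the C5 oxygen maps directly onto the pyranone.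
- The aryne precursor is cut at O–S, C4a–Si and C8–C(quaternary): phloroglucinol diether, O-prenylation, aromatic Claisen shift, carbamate-directed silylation, triflation. The acid is cut at the aryl–alkyne bond.
- Forward order: ring A is bought and its C8 side chain and silyl/triflate pair are installed (steps 1–6), the acid is made (steps 7–8), ring C is closed in one operation (step 9), C3 is hydroxylated (step 10) and the acetals are removed (step 11).
- Stereochemistry: the target has no stereocentre and no stereogenic double bond, so nothing has to be controlled.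

Key step: step 9

Remark: dienone 5 is the only chiral species on the route; it forms as a racemate and loses its stereocentre on tautomerisation.

**Route**

Step 1
Reactants: 1 phloroglucinol (benzene-1,3,5-triol)
Product: 2 diether phenol 3,5-bis(methoxymethoxy)phenol
Conditions: NaH (2.0 equiv), MOMCl (2.0 equiv), DMF, 0 °C to rt; chromatography
Reagents that add atoms: chloromethyl methyl ether (MOMCl), COCCl
Why: Williamson-type O-alkylation of the sodium phenoxide with the reactive chloromethyl ether, in which two equivalents should make the diether the main component of a statistical mixture that is separated by chromatography.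

Step 2
Reactants: 2 diether phenol 3,5-bis(methoxymethoxy)phenol; 3 prenyl bromide (1-bromo-3-methylbut-2-ene)
Product: 4 prenyl ether 1,3-bis(methoxymethoxy)-5-[(3-methylbut-2-en-1-yl)oxy]benzene
Conditions: K2CO3, acetone, reflux
Reagents that add atoms: none
Why: Williamson ether synthesis, in which the weakly basic carbonate in acetone should give clean O-alkylation of the single free phenol by the primary allylic bromide without C-prenylation.

Step 3
Reactants: 4 prenyl ether 1,3-bis(methoxymethoxy)-5-[(3-methylbut-2-en-1-yl)oxy]benzene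
Product: 6 ring A phenol 3,5-bis(methoxymethoxy)-2-(2-methylbut-3-en-2-yl)phenol, via Claisen dienone 5 (not isolated)
Conditions: PhNEt2, 190 °C, sealed tube, argon
Reagents that add atoms: none
Why: Aromatic Claisen rearrangement, in which the [3,3] shift carries the dimethyl-substituted allyl terminus to an ortho carbon (both are equivalent) and so creates the quaternary carbon on the future C8, tautomerisation of dienone 5 restores the arene, and the basic aniline solvent suppresses acid-catalysed closure of the phenol onto its alkene.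

Step 4
Reactants: 6 ring A phenol 3,5-bis(methoxymethoxy)-2-(2-methylbut-3-en-2-yl)phenol
Product: 7 carbamate 3,5-bis(methoxymethoxy)-2-(2-methylbut-3-en-2-yl)phenyl N-(propan-2-yl)carbamate
Conditions: i-PrNCO (1.5 equiv), Et3N (cat.), CH2Cl2, rt
Reagents that add atoms: isopropyl isocyanate, CC(C)N=C=O
Why: Amine-catalysed addition of the phenol to the isocyanate (carbamoylation) gives an N–H carbamate that becomes a strong ortho-directing group once N-silylated and can later be removed by elimination without attack at its hindered carbonyl.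

Step 5
Reactants: 7 carbamate 3,5-bis(methoxymethoxy)-2-(2-methylbut-3-en-2-yl)phenyl N-(propan-2-yl)carbamate
Product: 11 silyl carbamate 3,5-bis(methoxymethoxy)-2-(2-methylbut-3-en-2-yl)-6-(trimethylsilyl)phenyl N-(propan-2-yl)carbamate, via N-silyl carbamate 8 (not isolated), via aryllithium 9 (not isolated), via C,N-disilyl carbamate 10 (not isolated)
Conditions: Me3SiOTf (1.1 equiv), TMEDA, Et2O, 0 °C to rt; n-BuLi (2.2 equiv), TMEDA, –78 °C; Me3SiCl, –78 °C to rt; aq NH4Cl
Reagents that add atoms: chlorotrimethylsilane, C[Si](C)(C)Cl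
Why: Directed ortho-metalation, in which the N-silylated carbamate and the neighbouring acetal oxygen together steer n-BuLi to the one free position ortho to the carbamate (the future C4a) in preference to C6, which is flanked only by the two weaker acetal directors, after which Me3SiCl traps the aryllithium and the N–Si bond is lost on aqueous work-up.

Step 6
Reactants: 11 silyl carbamate 3,5-bis(methoxymethoxy)-2-(2-methylbut-3-en-2-yl)-6-(trimethylsilyl)phenyl N-(propan-2-yl)carbamate
Product: 13 silyl triflate 3,5-bis(methoxymethoxy)-2-(2-methylbut-3-en-2-yl)-6-(trimethylsilyl)phenyl trifluoromethanesulfonate, via silylphenol 12 (not isolated)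
Conditions: DBU (1.5 equiv), Et2NH (1.2 equiv), MeCN, 40 °C; then PhNTf2 (1.5 equiv), 40 °C
Reagents that add atoms: N-phenylbis(trifluoromethanesulfonimide) (PhNTf2), O=S(=O)(N(c1ccccc1)S(=O)(=O)C(F)(F)F)C(F)(F)F
Why: E1cB cleavage of the N–H carbamate (the isocyanate is scavenged by Et2NH as a urea) frees the phenoxide under base, so the acid-sensitive electron-rich arylsilane is never isolated as the phenol, and O-sulfonylation with PhNTf2 then gives the ortho-silylaryl triflate needed for fluoride-triggered aryne formation.

Step 7
Reactants: 14 4-iodophenol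
Product: 15 aryl iodide 1-iodo-4-(methoxymethoxy)benzene
Conditions: NaH, MOMCl, THF, 0 °C to rt
Reagents that add atoms: chloromethyl methyl ether (MOMCl), COCCl
Why: Williamson-type O-alkylation installs the same acetal used on ring A, so that a single acidic step can remove all three at the end.

Step 8
Reactants: 15 aryl iodide 1-iodo-4-(methoxymethoxy)benzene; 16 propiolic acid (prop-2-ynoic acid)
Product: 17 acid 3-[4-(methoxymethoxy)phenyl]prop-2-ynoic acid
Conditions: Pd(PPh3)4 (cat.), DBU (2.4 equiv), DMSO, 30 °C; then cold aq citric acid to pH 3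
Reagents that add atoms: none
Why: Copper-free Sonogashira coupling of the aryl iodide with propiolic acid as its amidinium carboxylate proceeds near room temperature, where decarboxylation of the arylpropiolic acid should be slow.

Step 9
Reactants: 13 silyl triflate 3,5-bis(methoxymethoxy)-2-(2-methylbut-3-en-2-yl)-6-(trimethylsilyl)phenyl trifluoromethanesulfonate; 17 acid 3-[4-(methoxymethoxy)phenyl]prop-2-ynoic acid
Product: 20 flavone 5,7-bis(methoxymethoxy)-2-[4-(methoxymethoxy)phenyl]-8-(2-methylbut-3-en-2-yl)-4H-chromen-4-one, via aryne 18 (not isolated), via hydroxyaryl ynone 19 (not isolated)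
Conditions: 13 (1.2 equiv), CsF (4 equiv), THF, 125 °C, sealed tube
Reagents that add atoms: none
Why: Fluoride removes the silyl group of 13 with loss of triflate to give aryne 18 (strained bond C4a–C8a), the caesium carboxylate of 17 adds through oxygen to C8a, the C4a aryl anion so formed attacks the ester carbonyl through a four-membered transition state (net insertion of the aryne into the acid C–O bond) to give the phenoxide of ynone 19, and the phenoxide adds to the ynone to close the pyranone, C3 taking up the proton released by the acid. The closest known reaction type is the fluoride-mediated insertion of arynes into the carbon–oxygen bond of carboxylic acids, which with 3-arylpropiolic acids runs on to flavones. Ring C is the only ring formed and it closes in the 6-endo-dig mode by oxa-Michael addition of the C8a oxygen to C2; no stereocentre is created. The selectivity needed is attack of oxygen at C8a and not at C4a: the C5 acetal oxygen, sigma-withdrawing and lying in the plane of the aryne, makes the remote carbon C8a the electrophilic one and stabilises the charge that develops at C4a, and the electron-releasing alkyl group at C8 distorts the aryne in the same sense. Only the bulk of the quaternary carbon at C8 opposes this, and a carboxylate oxygen is among the smallest nucleophiles available, so electronic control is expected to prevail. The side chain has no allylic hydrogen, which excludes an intramolecular ene reaction of the aryne, and the aprotic medium at 125 °C is chosen so that acyl transfer outruns protonation of the aryl anion to a simple aryl ester.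

Step 10
Reactants: 20 flavone 5,7-bis(methoxymethoxy)-2-[4-(methoxymethoxy)phenyl]-8-(2-methylbut-3-en-2-yl)-4H-chromen-4-one
Product: 23 flavonol triether 3-hydroxy-5,7-bis(methoxymethoxy)-2-[4-(methoxymethoxy)phenyl]-8-(2-methylbut-3-en-2-yl)-4H-chromen-4-one, via 3-lithioflavone 21 (not isolated), via 3-boronate 22 (not isolated)
Conditions: LiN(i-Pr)2 (2 equiv), THF, –78 °C; B(OMe)3, –78 to 0 °C; H2O2 (30% aq), AcOH, 0 °C to rt
Reagents that add atoms: hydrogen peroxide, OO
Why: Deprotonation–borylation–oxidation, in which the amide base removes the C3 hydrogen of the vinylogous ester (lithium held by the C4 oxygen), B(OMe)3 traps the vinyllithium and peroxide oxidises the C–B bond to the C3 hydroxyl under conditions that leave the isolated terminal alkene untouched.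

Step 11
Reactants: 23 flavonol triether 3-hydroxy-5,7-bis(methoxymethoxy)-2-[4-(methoxymethoxy)phenyl]-8-(2-methylbut-3-en-2-yl)-4H-chromen-4-one
Product: 24 target 3,5,7-trihydroxy-2-(4-hydroxyphenyl)-8-(2-methylbut-3-en-2-yl)-4H-chromen-4-one
Conditions: HCl (3 M aq), MeOH, 50 °C
Reagents that add atoms: none
Why: Acid-catalysed acetal methanolysis should remove the three methoxymethyl groups as dimethoxymethane, while the monosubstituted alkene on a quaternary carbon is not protonated under such mild acid, so closure of the C7 hydroxyl onto it is not expected.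

**Compound list**

1 | phloroglucinol (benzene-1,3,5-triol) | Oc1cc(O)cc(O)c1 | starting material
2 | 3,5-bis(methoxymethoxy)phenol | COCOc1cc(O)cc(OCOC)c1 | intermediate
3 | prenyl bromide (1-bromo-3-methylbut-2-ene) | CC(C)=CCBr | starting material
4 | 1,3-bis(methoxymethoxy)-5-[(3-methylbut-2-en-1-yl)oxy]benzene | CC(C)=CCOc1cc(OCOC)cc(OCOC)c1 | intermediate
5 | Claisen dienone, 3,5-bis(methoxymethoxy)-6-(2-methylbut-3-en-2-yl)cyclohexa-2,4-dien-1-one (racemic, formed in the flask) | C=CC(C)(C)C1C(=O)C=C(OCOC)C=C1OCOC | intermediate
6 | 3,5-bis(methoxymethoxy)-2-(2-methylbut-3-en-2-yl)phenol | C=CC(C)(C)c1c(O)cc(OCOC)cc1OCOC | intermediate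
7 | 3,5-bis(methoxymethoxy)-2-(2-methylbut-3-en-2-yl)phenyl N-(propan-2-yl)carbamate | C=CC(C)(C)c1c(OC(=O)NC(C)C)cc(OCOC)cc1OCOC | intermediate
8 | 3,5-bis(methoxymethoxy)-2-(2-methylbut-3-en-2-yl)phenyl N-(propan-2-yl)-N-(trimethylsilyl)carbamate (formed in the flask) | C=CC(C)(C)c1c(OC(=O)N(C(C)C)[Si](C)(C)C)cc(OCOC)cc1OCOC | intermediate
9 | aryllithium, 8 lithiated at the ring carbon between the carbamate and an acetal oxygen (formed in the flask) | C=CC(C)(C)c1c(OC(=O)N(C(C)C)[Si](C)(C)C)c([Li])c(OCOC)cc1OCOC | intermediate
10 | 3,5-bis(methoxymethoxy)-2-(2-methylbut-3-en-2-yl)-6-(trimethylsilyl)phenyl N-(propan-2-yl)-N-(trimethylsilyl)carbamate (formed in the flask) | C=CC(C)(C)c1c(OC(=O)N(C(C)C)[Si](C)(C)C)c([Si](C)(C)C)c(OCOC)cc1OCOC | intermediate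
11 | 3,5-bis(methoxymethoxy)-2-(2-methylbut-3-en-2-yl)-6-(trimethylsilyl)phenyl N-(propan-2-yl)carbamate | C=CC(C)(C)c1c(OC(=O)NC(C)C)c([Si](C)(C)C)c(OCOC)cc1OCOC | intermediate
12 | 3,5-bis(methoxymethoxy)-2-(2-methylbut-3-en-2-yl)-6-(trimethylsilyl)phenol (present as its amidinium phenoxide, formed in the flask) | C=CC(C)(C)c1c(O)c([Si](C)(C)C)c(OCOC)cc1OCOC | intermediate
13 | 3,5-bis(methoxymethoxy)-2-(2-methylbut-3-en-2-yl)-6-(trimethylsilyl)phenyl trifluoromethanesulfonate | C=CC(C)(C)c1c(OS(=O)(=O)C(F)(F)F)c([Si](C)(C)C)c(OCOC)cc1OCOC | intermediate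
14 | 4-iodophenol | Oc1ccc(I)cc1 | starting material
15 | 1-iodo-4-(methoxymethoxy)benzene | COCOc1ccc(I)cc1 | intermediate
16 | propiolic acid (prop-2-ynoic acid) | C#CC(=O)O | starting material
17 | 3-[4-(methoxymethoxy)phenyl]prop-2-ynoic acid | OC(=O)C#Cc1ccc(OCOC)cc1 | intermediate
18 | aryne, 1,2-didehydro-3,5-bis(methoxymethoxy)-6-(2-methylbut-3-en-2-yl)benzene (C4a≡C8a of the flavone, formed in the flask) | C=CC(C)(C)C1=C(OCOC)C=C(OCOC)C#C1 | intermediate
19 | 1-[2-hydroxy-4,6-bis(methoxymethoxy)-3-(2-methylbut-3-en-2-yl)phenyl]-3-[4-(methoxymethoxy)phenyl]prop-2-yn-1-one (as its phenoxide, formed in the flask) | C=CC(C)(C)c1c(O)c(C(=O)C#Cc2ccc(OCOC)cc2)c(OCOC)cc1OCOC | intermediate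
20 | 5,7-bis(methoxymethoxy)-2-[4-(methoxymethoxy)phenyl]-8-(2-methylbut-3-en-2-yl)-4H-chromen-4-one | C=CC(C)(C)c1c(OCOC)cc(OCOC)c2c(=O)cc(-c3ccc(OCOC)cc3)oc12 | intermediate
21 | 3-lithio derivative of flavone 20 (formed in the flask) | C=CC(C)(C)c1c(OCOC)cc(OCOC)c2c(=O)c([Li])c(-c3ccc(OCOC)cc3)oc12 | intermediate
22 | dimethyl {5,7-bis(methoxymethoxy)-2-[4-(methoxymethoxy)phenyl]-8-(2-methylbut-3-en-2-yl)-4-oxo-4H-chromen-3-yl}boronate (formed in the flask) | C=CC(C)(C)c1c(OCOC)cc(OCOC)c2c(=O)c(B(OC)OC)c(-c3ccc(OCOC)cc3)oc12 | intermediate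
23 | 3-hydroxy-5,7-bis(methoxymethoxy)-2-[4-(methoxymethoxy)phenyl]-8-(2-methylbut-3-en-2-yl)-4H-chromen-4-one | C=CC(C)(C)c1c(OCOC)cc(OCOC)c2c(=O)c(O)c(-c3ccc(OCOC)cc3)oc12 | intermediate
24 | 3,5,7-trihydroxy-2-(4-hydroxyphenyl)-8-(2-methylbut-3-en-2-yl)-4H-chromen-4-one | C=CC(C)(C)c1c(O)cc(O)c2c(=O)c(O)c(-c3ccc(O)cc3)oc12 | target

**Step count and risks**

Total step count: 11. Longest linear sequence: 9 steps (steps 1–6, then 9–11); the acid branch (steps 7–8) joins at step 9.

Steps most likely to fail:

1. Step 9. The carboxylate oxygen may be steered by the bulk of the C8 quaternary carbon to the wrong aryne carbon (C4a), the aryl anion may be protonated to a simple aryl ester before acyl transfer, or the alkynoic acid may decarboxylate at 125 °C. The fallback makes the same three bonds stepwise, with the regiochemistry fixed by the carbamate. It sets out from carbamate 7: the N-silylation and lithiation of step 5 are run as far as aryllithium 9, which is quenched at –78 °C, in place of Me3SiCl, with the Weinreb amide N-methoxy-N-methyl-3-[4-(methoxymethoxy)phenyl]prop-2-ynamide F1 (made from acid 17 with carbonyldiimidazole and MeNH(OMe)·HCl). This should give the N-silylated ynone carbamate F2, and aqueous work-up should leave 3,5-bis(methoxymethoxy)-2-{3-[4-(methoxymethoxy)phenyl]prop-2-ynoyl}-6-(2-methylbut-3-en-2-yl)phenyl N-(propan-2-yl)carbamate F3. DBU and Et2NH in MeCN at 40 °C (the cleavage conditions of step 6) then unmask the phenoxide of 19, which should close 6-endo-dig to flavone 20, where the route is rejoined.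

2. Step 5. The silyl triflate used for N-silylation may strip the acetal protecting groups, or the base may metalate C6 between the two acetal oxygens instead of the carbon next to the carbamate. The fallback places silicon by halogen–metal exchange and oxygen-to-carbon silyl migration instead of deprotonation. It sets out from phenol 2, which is brominated ortho to the hydroxyl (NBS, cat. i-Pr2NH, CH2Cl2, –78 °C) to 2-bromo-3,5-bis(methoxymethoxy)phenol F4. O-Prenylation with 3 (K2CO3, acetone) gives 2-bromo-1,5-bis(methoxymethoxy)-3-[(3-methylbut-2-en-1-yl)oxy]benzene F5, and heating as in step 3 (PhNEt2, 190 °C) should take it through the bromodienone F6 to the only free ortho carbon, giving 2-bromo-3,5-bis(methoxymethoxy)-6-(2-methylbut-3-en-2-yl)phenol F7. O-Silylation with (Me3Si)2NH in THF gives the aryl trimethylsilyl ether F8. With n-BuLi at –78 °C bromine is exchanged for lithium to give the aryllithium F9, the silyl group migrates from oxygen to carbon (retro-Brook rearrangement) to give the lithium salt of 12, and Tf2O added to the same flask should give 13, where the route is rejoined.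

3. Step 3. The free phenol may react further at the rearrangement temperature: isomerisation of the side chain by the abnormal Claisen pathway, ring closure of the hydroxyl onto the alkene, or loss of the prenyl group. The fallback does not let the phenol exist hot. It sets out from ether 4, which is heated in PhNEt2 containing butanoic anhydride so that phenol 6 is acylated as it forms, giving 3,5-bis(methoxymethoxy)-2-(2-methylbut-3-en-2-yl)phenyl butanoate F10. K2CO3 in MeOH at rt then releases 6, where the route is rejoined.

**Further compounds**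

F1 | step 9 | N-methoxy-N-methyl-3-[4-(methoxymethoxy)phenyl]prop-2-ynamide | CON(C)C(=O)C#Cc1ccc(OCOC)cc1
F2 | step 9 | 3,5-bis(methoxymethoxy)-2-{3-[4-(methoxymethoxy)phenyl]prop-2-ynoyl}-6-(2-methylbut-3-en-2-yl)phenyl N-(propan-2-yl)-N-(trimethylsilyl)carbamate | C=CC(C)(C)c1c(OC(=O)N(C(C)C)[Si](C)(C)C)c(C(=O)C#Cc2ccc(OCOC)cc2)c(OCOC)cc1OCOC
F3 | step 9 | 3,5-bis(methoxymethoxy)-2-{3-[4-(methoxymethoxy)phenyl]prop-2-ynoyl}-6-(2-methylbut-3-en-2-yl)phenyl N-(propan-2-yl)carbamate | C=CC(C)(C)c1c(OC(=O)NC(C)C)c(C(=O)C#Cc2ccc(OCOC)cc2)c(OCOC)cc1OCOC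
F4 | step 5 | 2-bromo-3,5-bis(methoxymethoxy)phenol | COCOc1cc(O)c(Br)c(OCOC)c1
F5 | step 5 | 2-bromo-1,5-bis(methoxymethoxy)-3-[(3-methylbut-2-en-1-yl)oxy]benzene | CC(C)=CCOc1cc(OCOC)cc(OCOC)c1Br
F6 | step 5 | 2-bromo-3,5-bis(methoxymethoxy)-6-(2-methylbut-3-en-2-yl)cyclohexa-2,4-dien-1-one (racemic, transient) | C=CC(C)(C)C1C(=O)C(Br)=C(OCOC)C=C1OCOC
F7 | step 5 | 2-bromo-3,5-bis(methoxymethoxy)-6-(2-methylbut-3-en-2-yl)phenol | C=CC(C)(C)c1c(O)c(Br)c(OCOC)cc1OCOC
F8 | step 5 | [2-bromo-3,5-bis(methoxymethoxy)-6-(2-methylbut-3-en-2-yl)phenoxy]trimethylsilane | C=CC(C)(C)c1c(O[Si](C)(C)C)c(Br)c(OCOC)cc1OCOC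
F9 | step 5 | aryllithium, F8 with lithium in place of bromine | C=CC(C)(C)c1c(O[Si](C)(C)C)c([Li])c(OCOC)cc1OCOC
F10 | step 3 | 3,5-bis(methoxymethoxy)-2-(2-methylbut-3-en-2-yl)phenyl butanoate | C=CC(C)(C)c1c(OC(=O)CCC)cc(OCOC)cc1OCOC
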